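The tetrahydrofuran is disconnected at the C4–C5 bond. C5 is the only ring carbon at the formaldehyde level on O1, and C4 carries the benzylic carbon next to ring B, whose 2- and 4-methoxy groups stabilise a cation there. A Prins closure of a methoxymethyl ether, the syn (E)-styrenyl homoallylic ether with a silyl-protected CH2OH, therefore forms the ring and the 4-benzylidene group in one operation, with C2 and C3 already set by a catalytic asymmetric allylboration. Hydrogenation of the exocyclic alkene on the face away from ring A and the C3 substituent then sets C4 all-cis, and desilylation gives the target.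

Key step: step 6

Remark: ring A is the 3,4,5-trimethoxyphenyl group on C2 and ring B the 2,4,5-trimethoxyphenyl group of the C4 benzyl unit; the target is read as the all-cis (2R,3R,4R) tetrahydrofuran; (R)-TRIP is (R)-3,3'-bis(2,4,6-triisopropylphenyl)-1,1'-binaphthyl-2,2'-diyl hydrogen phosphate; buta-1,3-diene (toluene solution), bis(pinacolato)diboron and (R)-TRIP are taken as purchasable.

Step 1
Reactants: 1 buta-1,3-diene; 2 bis(pinacolato)diboron
Product: 3 (Z)-1,4-bis(4,4,5,5-tetramethyl-1,3,2-dioxaborolan-2-yl)but-2-ene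
Conditions: Pt(PPh3)4 (3 mol%), toluene, 80 °C, sealed vessel, diene in excess
Reagents that add atoms: none
Why: Platinum-catalysed 1,4-diboration of a 1,3-diene, in which the B–B bond adds oxidatively to zerovalent platinum, the diene inserts in its s-cis form and reductive elimination places the second boron on the far terminus, which fixes the Z geometry; no stereocentre is formed.

Step 2
Reactants: 3 (Z)-1,4-bis(4,4,5,5-tetramethyl-1,3,2-dioxaborolan-2-yl)but-2-ene; 4 3,4,5-trimethoxybenzaldehyde
Product: 6 (1R,2R)-2-ethenyl-1-(3,4,5-trimethoxyphenyl)propane-1,3-diol, via boryl ether adduct 5 (not isolated)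
Conditions: (R)-TRIP (5 mol%), 4 Å molecular sieves, toluene, −30 °C; then NaOH aq., H2O2, THF, 0 °C to rt
Reagents that add atoms: hydrogen peroxide, OO
Why: Chiral-phosphoric-acid-catalysed allylboration of an aldehyde through a closed six-membered chair transition state, in which the Z geometry of the allyl boronate puts the CH2B group axial and so gives the syn pair (future C2 and C3), while the acid, hydrogen-bonded to a boronate oxygen and to the formyl hydrogen, exposes the Re face of the aldehyde and sets the carbinol carbon as R (the (R)-acid is chosen by analogy with crotyl pinacol boronates); alkaline peroxide then oxidises the remaining primary C–B bond without touching either stereocentre.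

Step 3
Reactants: 6 (1R,2R)-2-ethenyl-1-(3,4,5-trimethoxyphenyl)propane-1,3-diol
Product: 7 (1R,2R)-2-[(tert-butyldiphenylsilyloxy)methyl]-1-(3,4,5-trimethoxyphenyl)but-3-en-1-ol
Conditions: t-BuPh2SiCl (1.05 equiv), imidazole, CH2Cl2, 0 °C
Reagents that add atoms: tert-butyldiphenylsilyl chloride, CC(C)(C)[Si](Cl)(c1ccccc1)c1ccccc1
Why: Silylation of the primary hydroxyl in preference to the hindered secondary benzylic one on steric grounds; no stereocentre is affected.

Step 4
Reactants: 7 (1R,2R)-2-[(tert-butyldiphenylsilyloxy)methyl]-1-(3,4,5-trimethoxyphenyl)but-3-en-1-ol; 8 chloromethyl methyl ether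
Product: 9 (1R,2R)-1-(methoxymethoxy)-2-[(tert-butyldiphenylsilyloxy)methyl]-1-(3,4,5-trimethoxyphenyl)but-3-ene
Conditions: i-Pr2NEt, Bu4NI (cat.), CH2Cl2, 0 to 40 °C
Reagents that add atoms: none
Why: Base-mediated O-alkylation of the secondary alcohol by the reactive α-chloro ether (acetal formation of the Williamson type, accelerated by iodide); the silyl ether and the alkene are inert and the stereocentres are untouched.

Step 5
Reactants: 9 (1R,2R)-1-(methoxymethoxy)-2-[(tert-butyldiphenylsilyloxy)methyl]-1-(3,4,5-trimethoxyphenyl)but-3-ene; 10 1-iodo-2,4,5-trimethoxybenzene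
Product: 11 (1R,2R,3E)-1-(methoxymethoxy)-2-[(tert-butyldiphenylsilyloxy)methyl]-1-(3,4,5-trimethoxyphenyl)-4-(2,4,5-trimethoxyphenyl)but-3-ene
Conditions: Pd(OAc)2 (5 mol%), Bu4NCl, NaHCO3, DMF, 70 °C
Reagents that add atoms: none
Why: Mizoroki–Heck reaction under ligand-free phase-transfer conditions, in which the aryl iodide adds oxidatively to zerovalent palladium (formed in situ from the divalent palladium acetate), the terminal alkene inserts syn with the aryl group going to the CH2 terminus, and syn β-hydride elimination toward the benzylic hydrogen gives the conjugated E styrene without touching the two stereocentres.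

Step 6
Reactants: 11 (1R,2R,3E)-1-(methoxymethoxy)-2-[(tert-butyldiphenylsilyloxy)methyl]-1-(3,4,5-trimethoxyphenyl)-4-(2,4,5-trimethoxyphenyl)but-3-ene
Product: 14 (2R,3R)-3-[(tert-butyldiphenylsilyloxy)methyl]-4-[(Z)-2,4,5-trimethoxybenzylidene]-2-(3,4,5-trimethoxyphenyl)tetrahydrofuran, via oxocarbenium triflate 12 (not isolated), via benzylic cation triflate 13 (not isolated)
Conditions: Me3SiOTf (1.5 equiv), 2,6-di-tert-butyl-4-methylpyridine (2.5 equiv), CH2Cl2, −78 to −40 °C; NaHCO3 aq.
Reagents that add atoms: none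
Why: Me3SiOTf silylates the exposed methoxy oxygen of the acetal and expels MeOSiMe3 to give the O1=C5H2 oxocarbenium ion 12; C4 of the styrene attacks C5 to give the ring B benzylic cation 13, from which the hindered pyridine removes the C4 proton to leave the exocyclic alkene. The closest known reaction type is the Prins (acetal-initiated cation–olefin) cyclisation of methoxymethyl ethers of aryl-substituted homoallylic alcohols, which gives 3-substituted tetrahydrofurans through a benzylic cation. The one ring formed (O1–C2–C3–C4–C5) closes 5-exo-trig through the new C5–C4 bond; the 6-endo alternative would put the charge on a secondary carbon, whereas here it sits on the carbon conjugated to the 2- and 4-methoxy groups of ring B. No stereocentre is created, since C4 ends sp2, C2 and C3 are not involved and keep their syn R,R arrangement, and the Z geometry follows from ring B turning away from the C3 substituent during proton loss. Proton loss must beat capture of the cation by ring A (a bridging Friedel–Crafts closure) or by the silyl ether oxygen; both captures need the cationic carbon cis to the C2 and C3 groups, which is the disfavoured sense of closure, and the excess hindered base at low temperature should drain the cation by elimination. Ionisation at the acetal carbon, not at the benzylic C2–O bond, rests on the steric shielding of the inner oxygen and the modest donor power of ring A, and the tert-butyldiphenylsilyl ether is kept because its hindered oxygen is a poor nucleophile and the group tolerates the silyl triflate.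

Step 7
Reactants: 14 (2R,3R)-3-[(tert-butyldiphenylsilyloxy)methyl]-4-[(Z)-2,4,5-trimethoxybenzylidene]-2-(3,4,5-trimethoxyphenyl)tetrahydrofuran
Product: 15 (2R,3R,4R)-3-[(tert-butyldiphenylsilyloxy)methyl]-4-(2,4,5-trimethoxybenzyl)-2-(3,4,5-trimethoxyphenyl)tetrahydrofuran
Conditions: H2 (1 atm), 5% Rh/Al2O3, EtOAc, rt
Reagents that add atoms: none
Why: Heterogeneous syn hydrogenation on the alkene face opposite ring A and the CH2OSi group (both on the same side of the ring), which delivers hydrogen to C4 from the open face and so sets C4 as R with the benzyl group cis to both neighbours; rhodium on alumina is chosen because it is slow to hydrogenolyse the benzylic C2–O and allylic C5–O bonds and to migrate the double bond.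

Step 8
Reactants: 15 (2R,3R,4R)-3-[(tert-butyldiphenylsilyloxy)methyl]-4-(2,4,5-trimethoxybenzyl)-2-(3,4,5-trimethoxyphenyl)tetrahydrofuran
Product: 16 [(2R,3R,4R)-4-(2,4,5-trimethoxybenzyl)-2-(3,4,5-trimethoxyphenyl)tetrahydrofuran-3-yl]methanol
Conditions: Bu4NF, THF, 0 °C to rt
Reagents that add atoms: none
Why: Fluoride-induced cleavage of the Si–O bond, driven by the strong Si–F bond; the ring ether, the aryl methyl ethers and the three stereocentres are unaffected.

Compound list
1 | buta-1,3-diene | C=CC=C | starting material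
2 | bis(pinacolato)diboron | CC1(C)OB(OC1(C)C)B1OC(C)(C)C(C)(C)O1 | starting material
3 | (Z)-1,4-bis(4,4,5,5-tetramethyl-1,3,2-dioxaborolan-2-yl)but-2-ene | CC1(C)OB(C/C=C\CB2OC(C)(C)C(C)(C)O2)OC1(C)C | intermediate
4 | 3,4,5-trimethoxybenzaldehyde | COc1cc(C=O)cc(OC)c1OC | starting material
5 | boryl ether adduct, 2-{(1R,2S)-2-[(pinacolboryl)methyl]-1-(3,4,5-trimethoxyphenyl)but-3-enyloxy}-4,4,5,5-tetramethyl-1,3,2-dioxaborolane (not isolated) | CC1(C)OB(O[C@@H](c2cc(OC)c(OC)c(OC)c2)[C@@H](CB3OC(C)(C)C(C)(C)O3)C=C)OC1(C)C | intermediate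
6 | (1R,2R)-2-ethenyl-1-(3,4,5-trimethoxyphenyl)propane-1,3-diol | O[C@@H](c1cc(OC)c(OC)c(OC)c1)[C@@H](CO)C=C | intermediate
7 | (1R,2R)-2-[(tert-butyldiphenylsilyloxy)methyl]-1-(3,4,5-trimethoxyphenyl)but-3-en-1-ol | O[C@@H](c1cc(OC)c(OC)c(OC)c1)[C@@H](CO[Si](c2ccccc2)(c3ccccc3)C(C)(C)C)C=C | intermediate
8 | chloromethyl methyl ether | COCCl | starting material
9 | (1R,2R)-1-(methoxymethoxy)-2-[(tert-butyldiphenylsilyloxy)methyl]-1-(3,4,5-trimethoxyphenyl)but-3-ene | COCO[C@@H](c1cc(OC)c(OC)c(OC)c1)[C@@H](CO[Si](c2ccccc2)(c3ccccc3)C(C)(C)C)C=C | intermediate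
10 | 1-iodo-2,4,5-trimethoxybenzene | COc1cc(OC)c(I)cc1OC | starting material
11 | (1R,2R,3E)-1-(methoxymethoxy)-2-[(tert-butyldiphenylsilyloxy)methyl]-1-(3,4,5-trimethoxyphenyl)-4-(2,4,5-trimethoxyphenyl)but-3-ene (Prins precursor) | COCO[C@@H](c1cc(OC)c(OC)c(OC)c1)[C@@H](CO[Si](c2ccccc2)(c3ccccc3)C(C)(C)C)/C=C/c4cc(OC)c(OC)cc4OC | intermediate
12 | oxocarbenium triflate, O1=C5H2 ion of 11 after loss of methoxide (not isolated) | C=[O+][C@@H](c1cc(OC)c(OC)c(OC)c1)[C@@H](CO[Si](c2ccccc2)(c3ccccc3)C(C)(C)C)/C=C/c4cc(OC)c(OC)cc4OC.[O-]S(=O)(=O)C(F)(F)F | intermediate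
13 | benzylic cation triflate, (2R,3R)-tetrahydrofuran with C4 bearing the 2,4,5-trimethoxyphenylmethylium carbon, C4 configuration transient (not isolated) | COc1cc(OC)c(OC)cc1[CH+]C5CO[C@@H](c2cc(OC)c(OC)c(OC)c2)[C@H]5CO[Si](c3ccccc3)(c4ccccc4)C(C)(C)C.[O-]S(=O)(=O)C(F)(F)F | intermediate
14 | (2R,3R)-3-[(tert-butyldiphenylsilyloxy)methyl]-4-[(Z)-2,4,5-trimethoxybenzylidene]-2-(3,4,5-trimethoxyphenyl)tetrahydrofuran | COc1cc(OC)c(OC)cc1/C=C5\CO[C@@H](c2cc(OC)c(OC)c(OC)c2)[C@H]5CO[Si](c3ccccc3)(c4ccccc4)C(C)(C)C | intermediate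
15 | (2R,3R,4R)-3-[(tert-butyldiphenylsilyloxy)methyl]-4-(2,4,5-trimethoxybenzyl)-2-(3,4,5-trimethoxyphenyl)tetrahydrofuran | COc1cc(OC)c(OC)cc1C[C@H]1CO[C@@H](c2cc(OC)c(OC)c(OC)c2)[C@H]1CO[Si](c3ccccc3)(c4ccccc4)C(C)(C)C | intermediate
16 | [(2R,3R,4R)-4-(2,4,5-trimethoxybenzyl)-2-(3,4,5-trimethoxyphenyl)tetrahydrofuran-3-yl]methanol | COc1cc(OC)c(OC)cc1C[C@H]1CO[C@@H](c2cc(OC)c(OC)c(OC)c2)[C@H]1CO | target

Total steps: 8. Longest linear sequence: 8 steps (1 to 16).

Steps most likely to fail

1. Step 6 (Prins closure). The benzylic cation may be captured instead of losing a proton (Friedel–Crafts attack by ring A, attack by the silyl ether oxygen, or an adventitious nucleophile). The acetal may also ionise at the wrong C–O bond, or the acid-sensitive product styrene may be re-protonated. Fallback: the cationic closure is replaced by classical benzylidene-lactone chemistry, in which C5 is brought in at the carboxyl level and no benzylic cation occurs. It sets out from 7. Hydroboration–oxidation (9-BBN, THF; NaBO3·4H2O) should give (1R,2R)-2-[(tert-butyldiphenylsilyloxy)methyl]-1-(3,4,5-trimethoxyphenyl)butane-1,4-diol F1. TEMPO/PhI(OAc)2 should oxidise the primary alcohol and the lactol that forms to the cis-lactone (4R,5R)-4-[(tert-butyldiphenylsilyloxy)methyl]-5-(3,4,5-trimethoxyphenyl)dihydrofuran-2(3H)-one F2. Its lithium enolate (LiN(SiMe3)2, THF, −78 °C) is added to commercial 2,4,5-trimethoxybenzaldehyde (COc1cc(OC)c(C=O)cc1OC) to give the β-hydroxy lactone (4R,5R)-3-[hydroxy(2,4,5-trimethoxyphenyl)methyl]-4-[(tert-butyldiphenylsilyloxy)methyl]-5-(3,4,5-trimethoxyphenyl)dihydrofuran-2(3H)-one F3 as a mixture at the two new centres. Mesylation and elimination (MsCl, excess Et3N, CH2Cl2, 0 °C to rt) should give the conjugated lactone (3E,4R,5R)-3-(2,4,5-trimethoxybenzylidene)-4-[(tert-butyldiphenylsilyloxy)methyl]-5-(3,4,5-trimethoxyphenyl)dihydrofuran-2(3H)-one F4. Hydrogenation (H2, Rh/Al2O3, EtOAc) on the face opposite the two ring substituents should give the all-cis lactone (3R,4R,5R)-3-(2,4,5-trimethoxybenzyl)-4-[(tert-butyldiphenylsilyloxy)methyl]-5-(3,4,5-trimethoxyphenyl)dihydrofuran-2(3H)-one F5. LiBH4 in THF should reduce it to (1R,2R,3R)-2-[(tert-butyldiphenylsilyloxy)methyl]-3-(2,4,5-trimethoxybenzyl)-1-(3,4,5-trimethoxyphenyl)butane-1,4-diol F6. A Mitsunobu cyclodehydration (PPh3, diisopropyl azodicarboxylate, THF) activates the primary hydroxyl and closes the O1–C5 bond with retention at C2. The route is rejoined at 15, so steps 4 to 7 are bypassed.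

2. Step 2 (asymmetric allylboration). Facial control in the allyl transfer from the bifunctional diboron reagent may be insufficient, or an uncatalysed background reaction may erode the enantiomeric purity. Fallback: boron and Brønsted-acid catalysis are replaced by a Lewis-base-catalysed allyltrichlorosilane addition. It sets out from 4 and commercial (Z)-but-2-ene-1,4-diol (OC/C=C\CO). Monosilylation (NaH, t-BuPh2SiCl, THF) should give (Z)-4-(tert-butyldiphenylsilyloxy)but-2-en-1-ol F7. MsCl, LiCl and 2,4,6-collidine in DMF should give the allylic chloride tert-butyl{[(Z)-4-chlorobut-2-enyl]oxy}diphenylsilane F8. HSiCl3, CuCl and i-Pr2NEt in Et2O should give, with retention of alkene geometry, tert-butyldiphenyl{[(Z)-4-(trichlorosilyl)but-2-enyl]oxy}silane F9. Its addition to 4 under a chiral bisphosphoramide Lewis base (i-Pr2NEt, CH2Cl2, −78 °C) proceeds through a closed chair at hexacoordinate silicon, so the Z geometry again gives the syn pair and the catalyst antipode is chosen for Re-face attack. Aqueous NaHCO3 work-up gives 7 directly; the route is rejoined at 7 and step 3 is skipped.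

3. Step 7 (hydrogenation). Facial discrimination may be poor, the double bond may migrate into the ring before reduction (which would scramble C3), the benzylic or allylic C–O bonds may be hydrogenolysed, or the arenes may be over-reduced. Fallback: metal-free diimide reduction of 14 (2-nitrobenzenesulfonylhydrazide, Et3N, CH2Cl2, rt, reagent in excess). Diimide transfers both hydrogens in one concerted syn step to the same open face, with no metal hydride that could isomerise the alkene or cleave C–O bonds. It sets out from 14 and returns at 15; no new compound arises (F0).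

Further compounds
F1 | step 6 | (1R,2R)-2-[(tert-butyldiphenylsilyloxy)methyl]-1-(3,4,5-trimethoxyphenyl)butane-1,4-diol | O[C@@H](c1cc(OC)c(OC)c(OC)c1)[C@@H](CO[Si](c2ccccc2)(c3ccccc3)C(C)(C)C)CCO
F2 | step 6 | (4R,5R)-4-[(tert-butyldiphenylsilyloxy)methyl]-5-(3,4,5-trimethoxyphenyl)dihydrofuran-2(3H)-one | O=C1O[C@@H](c2cc(OC)c(OC)c(OC)c2)[C@@H](CO[Si](c3ccccc3)(c4ccccc4)C(C)(C)C)C1
F3 | step 6 | (4R,5R)-3-[hydroxy(2,4,5-trimethoxyphenyl)methyl]-4-[(tert-butyldiphenylsilyloxy)methyl]-5-(3,4,5-trimethoxyphenyl)dihydrofuran-2(3H)-one, mixture at C3 and the carbinol carbon | O=C1O[C@@H](c2cc(OC)c(OC)c(OC)c2)[C@@H](CO[Si](c3ccccc3)(c4ccccc4)C(C)(C)C)C1C(O)c5cc(OC)c(OC)cc5OC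
F4 | step 6 | (3E,4R,5R)-3-(2,4,5-trimethoxybenzylidene)-4-[(tert-butyldiphenylsilyloxy)methyl]-5-(3,4,5-trimethoxyphenyl)dihydrofuran-2(3H)-one | O=C1O[C@@H](c2cc(OC)c(OC)c(OC)c2)[C@@H](CO[Si](c3ccccc3)(c4ccccc4)C(C)(C)C)/C1=C\c5cc(OC)c(OC)cc5OC
F5 | step 6 | (3R,4R,5R)-3-(2,4,5-trimethoxybenzyl)-4-[(tert-butyldiphenylsilyloxy)methyl]-5-(3,4,5-trimethoxyphenyl)dihydrofuran-2(3H)-one | O=C1O[C@@H](c2cc(OC)c(OC)c(OC)c2)[C@@H](CO[Si](c3ccccc3)(c4ccccc4)C(C)(C)C)[C@H]1Cc5cc(OC)c(OC)cc5OC
F6 | step 6 | (1R,2R,3R)-2-[(tert-butyldiphenylsilyloxy)methyl]-3-(2,4,5-trimethoxybenzyl)-1-(3,4,5-trimethoxyphenyl)butane-1,4-diol | O[C@@H](c1cc(OC)c(OC)c(OC)c1)[C@@H](CO[Si](c2ccccc2)(c3ccccc3)C(C)(C)C)[C@H](CO)Cc4cc(OC)c(OC)cc4OC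
F7 | step 2 | (Z)-4-(tert-butyldiphenylsilyloxy)but-2-en-1-ol | OC/C=C\CO[Si](c1ccccc1)(c2ccccc2)C(C)(C)C
F8 | step 2 | tert-butyl{[(Z)-4-chlorobut-2-enyl]oxy}diphenylsilane | ClC/C=C\CO[Si](c1ccccc1)(c2ccccc2)C(C)(C)C
F9 | step 2 | tert-butyldiphenyl{[(Z)-4-(trichlorosilyl)but-2-enyl]oxy}silane | Cl[Si](Cl)(Cl)C/C=C\CO[Si](c1ccccc1)(c2ccccc2)C(C)(C)C
F0 | step 7 | none | none
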